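The seven-membered ring is disconnected by excising its two adjacent methyl-bearing carbons, C6 and C7, which sit between the benzylic C5 and the C8 methylene beside the spiro carbon C9. This leaves a spiro-fused cyclohexadienone indanone, whose five-membered ring closes easily when a syringyl phenoxide attacks a bromomethyl ketone through its para carbon. In the key step rhodium cleaves the indanone C(=O)–CH2 bond and but-2-yne is stitched in, forming both new C–C bonds and enlarging the ring from five to seven members in one operation. The three stereocentres follow from two catalyst-controlled ketone reductions, a hydroxyl-directed hydrogenation, one epimerisation and a Mitsunobu inversion.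

Key step: step 5

Remark: locants follow the benzo[7]annulene ring (C5 oxygen-bearing benzylic carbon, C6 and C7 methyl-bearing carbons, C8 methylene, C9 spiro carbon; primed locants belong to the cyclohexadienone ring); the target SMILES is read as 5R,6S,7R, i.e. the 6-methyl group trans to both the 7-methyl and the 5-acetoxy group; boronate 3 and but-2-yne are taken as purchased.

Step 1
Reactants: 1 3,4,5-trimethoxyacetophenone
Product: 2 1-(2-bromo-3,4,5-trimethoxyphenyl)ethan-1-one
Conditions: NBS (1.05 equiv), MeCN, rt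
Reagents that add atoms: N-bromosuccinimide, BrN1C(=O)CCC1=O
Why: Electrophilic aromatic bromination with NBS in acetonitrile should take place on the ring, whose two equivalent free positions are each ortho and para to a methoxy group, because without acid or a radical initiator the acetyl methyl group does not enolise or brominate.

Step 2
Reactants: 2 1-(2-bromo-3,4,5-trimethoxyphenyl)ethan-1-one; 3 2,6-dimethoxy-4-(4,4,5,5-tetramethyl-1,3,2-dioxaborolan-2-yl)phenol
Product: 4 1-(4'-hydroxy-3',4,5,5',6-pentamethoxybiphenyl-2-yl)ethan-1-one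
Conditions: Pd(OAc)2 (3 mol%), SPhos (6 mol%), K3PO4 (3 equiv), toluene/H2O 10:1, 90 °C
Reagents that add atoms: none
Why: Suzuki–Miyaura coupling with a dialkylbiarylphosphine ligand should couple the doubly ortho-substituted bromide, the free phenol of the boronate merely consuming one equivalent of base.

Step 3
Reactants: 4 1-(4'-hydroxy-3',4,5,5',6-pentamethoxybiphenyl-2-yl)ethan-1-one
Product: 6 2-bromo-1-[4'-(tert-butyldimethylsilyloxy)-3',4,5,5',6-pentamethoxybiphenyl-2-yl]ethan-1-one, via bis-silyl enol ether 5 (not isolated)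
Conditions: TBSOTf (2.3 equiv), Et3N (2.6 equiv), CH2Cl2, 0 °C; NaHCO3 wash; then NBS (1.0 equiv), THF, −78 °C
Reagents that add atoms: tert-butyldimethylsilyl trifluoromethanesulfonate, CC(C)(C)[Si](C)(C)OS(=O)(=O)C(F)(F)F; N-bromosuccinimide, BrN1C(=O)CCC1=O
Why: Soft enolisation and silylation turns the only enolisable ketone into its silyl enol ether while capping the phenol, so that NBS brominates the far more nucleophilic enol ether (α-bromination of a ketone through its silyl enol ether) and the electron-rich syringyl ring, which bromine or CuBr2 would attack, is left alone.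

Step 4
Reactants: 6 2-bromo-1-[4'-(tert-butyldimethylsilyloxy)-3',4,5,5',6-pentamethoxybiphenyl-2-yl]ethan-1-one
Product: 8 3,5,5',6',7'-pentamethoxyspiro[cyclohexa-2,5-diene-1,1'-indane]-3',4-dione, via cesium phenoxide 7 (not isolated)
Conditions: CsF (1.5 equiv), DMF (0.01 M), 0 °C to rt
Reagents that add atoms: none
Why: Fluoride removes the aryl silyl group and the naked phenoxide alkylates through its para carbon in a dearomatising 5-exo-tet SN2 displacement (Winstein Ar1-5 phenoxide participation), since the oxygen and the methoxy-bearing ortho carbons cannot reach the bromomethyl group within the same molecule and high dilution suppresses intermolecular O-alkylation.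

Step 5
Reactants: 8 3,5,5',6',7'-pentamethoxyspiro[cyclohexa-2,5-diene-1,1'-indane]-3',4-dione; 9 but-2-yne
Product: 12 1,2,3,3',5'-pentamethoxy-6,7-dimethylspiro[benzo[7]annulene-9,1'-cyclohexa[2,5]diene]-4',5(8H)-dione, via indanone pyridyl ketimine 10 (not isolated), via ring-enlarged pyridyl ketimine 11 (not isolated)
Conditions: [Rh(C2H4)2Cl]2 (5 mol%), IMes (1,3-dimesitylimidazol-2-ylidene, 12 mol%), 2-amino-3-picoline (30 mol%), TsOH·H2O (10 mol%), H2O (1 equiv), but-2-yne (5 equiv), 1,4-dioxane, 130 °C, sealed tube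
Reagents that add atoms: none
Why: The aminopyridine condenses reversibly with the indanone carbonyl and its ring nitrogen steers monovalent rhodium into the imidoyl–CH2 bond to give a six-membered rhodacycle; but-2-yne inserts into a Rh–C bond and C–C reductive elimination from the resulting eight-membered rhodacycle releases the enone ketimine, which water hydrolyses with return of the amine. The closest known reaction type is the rhodium-catalysed, aminopyridine-directed C–C activation of 1-indanones with two-carbon insertion of ethylene or internal alkynes to give benzocycloheptenones. The seven-membered ring is closed by ring enlargement through reductive elimination and not by an end-to-end cyclisation, so no medium-ring closure has to be paid for. No stereocentre is formed. The step needs cleavage of the acyl–CH2 bond and not the acyl–aryl bond, which the imine geometry with the pyridyl group on the CH2 side should secure, and condensation at the indanone carbonyl only, which should hold because the dienone carbonyl is cross-conjugated and flanked by two methoxy-bearing sp2 carbons. The quaternary spiro carbon offers no β-hydrogen to the alkyl–rhodium bond, the symmetric alkyne removes any regiochemical question, and the acid is kept low and buffered by excess aminopyridine to avoid a dienone–phenol rearrangement.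

Step 6
Reactants: 12 1,2,3,3',5'-pentamethoxy-6,7-dimethylspiro[benzo[7]annulene-9,1'-cyclohexa[2,5]diene]-4',5(8H)-dione
Product: 13 (5S)-5-hydroxy-1,2,3,3',5'-pentamethoxy-6,7-dimethyl-5,8-dihydrospiro[benzo[7]annulene-9,1'-cyclohexa[2,5]dien]-4'-one
Conditions: RuCl(p-cymene)[(S,S)-TsDPEN] (3 mol%), HCO2H/Et3N (1:1), CH2Cl2, 30 °C
Reagents that add atoms: none
Why: Noyori–Ikariya asymmetric transfer hydrogenation should reduce only the benzo-fused aryl ketone, because hydride and proton are passed to a carbonyl whose arene is held by a CH/π contact to the cymene ligand while the non-aryl dienone carbonyl and the tetrasubstituted alkene are poor acceptors, and the (S,S)-ligand sets C5 as S by catalyst control in the sense known for 1-tetralone.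

Step 7
Reactants: 13 (5S)-5-hydroxy-1,2,3,3',5'-pentamethoxy-6,7-dimethyl-5,8-dihydrospiro[benzo[7]annulene-9,1'-cyclohexa[2,5]dien]-4'-one
Product: 14 (5S,6R,7R)-5-hydroxy-1,2,3,3',5'-pentamethoxy-6,7-dimethyl-5,6,7,8-tetrahydrospiro[benzo[7]annulene-9,1'-cyclohexa[2,5]dien]-4'-one
Conditions: [Ir(cod)(PCy3)(py)]PF6 (10 mol%), H2 (1 atm), CH2Cl2, 0 °C to rt
Reagents that add atoms: none
Why: In this hydroxyl-directed homogeneous hydrogenation the C5 hydroxyl binds the cationic iridium centre and both hydrogen atoms are added to the tetrasubstituted C6=C7 bond on the hydroxyl face, which fixes C7 as R (and C6, for the time being, as R) under substrate control, while the electron-poor, undirected double bonds of the dienone should react much more slowly.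

Step 8
Reactants: 14 (5S,6R,7R)-5-hydroxy-1,2,3,3',5'-pentamethoxy-6,7-dimethyl-5,6,7,8-tetrahydrospiro[benzo[7]annulene-9,1'-cyclohexa[2,5]dien]-4'-one
Product: 16 (6S,7R)-1,2,3,3',5'-pentamethoxy-6,7-dimethyl-7,8-dihydrospiro[benzo[7]annulene-9,1'-cyclohexa[2,5]diene]-4',5(6H)-dione, via cis-dimethyl ketone 15 (not isolated)
Conditions: Dess–Martin periodinane (1.3 equiv), NaHCO3, CH2Cl2, 0 °C to rt; then DBU (0.3 equiv), CH2Cl2, rt
Reagents that add atoms: none
Why: Dess–Martin oxidation returns the C5 ketone under buffered conditions that spare the dienone, and reversible enolisation with DBU then epimerises only C6 to the more stable trans-6,7-dimethyl ketone, in which both methyl groups sit equatorially on the chair-like seven-membered ring, while C7 has no acidic hydrogen and keeps its configuration.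

Step 9
Reactants: 16 (6S,7R)-1,2,3,3',5'-pentamethoxy-6,7-dimethyl-7,8-dihydrospiro[benzo[7]annulene-9,1'-cyclohexa[2,5]diene]-4',5(6H)-dione
Product: 17 (5S,6S,7R)-5-hydroxy-1,2,3,3',5'-pentamethoxy-6,7-dimethyl-5,6,7,8-tetrahydrospiro[benzo[7]annulene-9,1'-cyclohexa[2,5]dien]-4'-one
Conditions: RuCl(p-cymene)[(S,S)-TsDPEN] (3 mol%), HCO2H/Et3N (1:1), CH2Cl2, 30 °C
Reagents that add atoms: none
Why: The same asymmetric transfer hydrogenation again picks the aryl ketone over the dienone carbonyl, and the (S,S)-catalyst should pass hydride to the outer face of C5, away from the pseudo-axial dienone carbon on C9, so that catalyst and substrate control act together (as in the cis-selective reductions of 2-alkyl-1-tetralones) and C5 is set as S, cis to the C6 methyl group.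

Step 10
Reactants: 17 (5S,6S,7R)-5-hydroxy-1,2,3,3',5'-pentamethoxy-6,7-dimethyl-5,6,7,8-tetrahydrospiro[benzo[7]annulene-9,1'-cyclohexa[2,5]dien]-4'-one
Product: 18 (5R,6S,7R)-1,2,3,3',5'-pentamethoxy-6,7-dimethyl-4'-oxo-5,6,7,8-tetrahydrospiro[benzo[7]annulene-9,1'-cyclohexa[2,5]dien]-5-yl acetate (CNP0143674.1)
Conditions: PPh3 (2 equiv), DIAD (2 equiv), AcOH (3 equiv), toluene, 0 °C to rt
Reagents that add atoms: acetic acid, CC(=O)O
Why: Mitsunobu esterification turns the benzylic hydroxyl into an oxyphosphonium leaving group that acetate displaces by SN2 from the open outer face, inverting C5 from S to R and thereby placing the acetoxy group trans to the C6 methyl group as in the target.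

Compound list
1 | 3,4,5-trimethoxyacetophenone | CC(=O)c1cc(OC)c(OC)c(OC)c1 | starting material
2 | 1-(2-bromo-3,4,5-trimethoxyphenyl)ethan-1-one | CC(=O)c1cc(OC)c(OC)c(OC)c1Br | intermediate
3 | 2,6-dimethoxy-4-(4,4,5,5-tetramethyl-1,3,2-dioxaborolan-2-yl)phenol | COc1cc(cc(OC)c1O)B1OC(C)(C)C(C)(C)O1 | starting material
4 | 1-(4'-hydroxy-3',4,5,5',6-pentamethoxybiphenyl-2-yl)ethan-1-one | CC(=O)c1cc(OC)c(OC)c(OC)c1-c1cc(OC)c(O)c(OC)c1 | intermediate
5 | 2-[1-(tert-butyldimethylsilyloxy)vinyl]-4'-(tert-butyldimethylsilyloxy)-3',4,5,5',6-pentamethoxybiphenyl (not isolated) | C=C(O[Si](C)(C)C(C)(C)C)c1cc(OC)c(OC)c(OC)c1-c1cc(OC)c(O[Si](C)(C)C(C)(C)C)c(OC)c1 | intermediate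
6 | 2-bromo-1-[4'-(tert-butyldimethylsilyloxy)-3',4,5,5',6-pentamethoxybiphenyl-2-yl]ethan-1-one | BrCC(=O)c1cc(OC)c(OC)c(OC)c1-c1cc(OC)c(O[Si](C)(C)C(C)(C)C)c(OC)c1 | intermediate
7 | cesium 2'-(bromoacetyl)-3,4',5,5',6'-pentamethoxybiphenyl-4-olate (not isolated) | [Cs+].[O-]c1c(OC)cc(cc1OC)-c1c(OC)c(OC)c(OC)cc1C(=O)CBr | intermediate
8 | 3,5,5',6',7'-pentamethoxyspiro[cyclohexa-2,5-diene-1,1'-indane]-3',4-dione | COC1=CC2(C=C(OC)C1=O)CC(=O)c1cc(OC)c(OC)c(OC)c12 | intermediate
9 | but-2-yne | CC#CC | starting material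
10 | N-(3-methylpyridin-2-yl) ketimine of 8 at C3' (not isolated) | COC1=CC2(C=C(OC)C1=O)CC(=Nc1ncccc1C)c1cc(OC)c(OC)c(OC)c12 | intermediate
11 | N-(3-methylpyridin-2-yl) ketimine of 12 at C5 (not isolated) | COC1=CC2(C=C(OC)C1=O)CC(C)=C(C)C(=Nc1ncccc1C)c1cc(OC)c(OC)c(OC)c12 | intermediate
12 | 1,2,3,3',5'-pentamethoxy-6,7-dimethylspiro[benzo[7]annulene-9,1'-cyclohexa[2,5]diene]-4',5(8H)-dione | COC1=CC2(C=C(OC)C1=O)CC(C)=C(C)C(=O)c1cc(OC)c(OC)c(OC)c12 | intermediate
13 | (5S)-5-hydroxy-1,2,3,3',5'-pentamethoxy-6,7-dimethyl-5,8-dihydrospiro[benzo[7]annulene-9,1'-cyclohexa[2,5]dien]-4'-one | COC1=CC2(C=C(OC)C1=O)CC(C)=C(C)[C@H](O)c1cc(OC)c(OC)c(OC)c12 | intermediate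
14 | (5S,6R,7R)-5-hydroxy-1,2,3,3',5'-pentamethoxy-6,7-dimethyl-5,6,7,8-tetrahydrospiro[benzo[7]annulene-9,1'-cyclohexa[2,5]dien]-4'-one | COC1=CC2(C=C(OC)C1=O)C[C@@H](C)[C@@H](C)[C@H](O)c1cc(OC)c(OC)c(OC)c12 | intermediate
15 | (6R,7R)-1,2,3,3',5'-pentamethoxy-6,7-dimethyl-7,8-dihydrospiro[benzo[7]annulene-9,1'-cyclohexa[2,5]diene]-4',5(6H)-dione, cis-dimethyl (not isolated) | COC1=CC2(C=C(OC)C1=O)C[C@@H](C)[C@@H](C)C(=O)c1cc(OC)c(OC)c(OC)c12 | intermediate
16 | (6S,7R)-1,2,3,3',5'-pentamethoxy-6,7-dimethyl-7,8-dihydrospiro[benzo[7]annulene-9,1'-cyclohexa[2,5]diene]-4',5(6H)-dione, trans-dimethyl | COC1=CC2(C=C(OC)C1=O)C[C@@H](C)[C@H](C)C(=O)c1cc(OC)c(OC)c(OC)c12 | intermediate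
17 | (5S,6S,7R)-5-hydroxy-1,2,3,3',5'-pentamethoxy-6,7-dimethyl-5,6,7,8-tetrahydrospiro[benzo[7]annulene-9,1'-cyclohexa[2,5]dien]-4'-one | COC1=CC2(C=C(OC)C1=O)C[C@@H](C)[C@H](C)[C@H](O)c1cc(OC)c(OC)c(OC)c12 | intermediate
18 | (5R,6S,7R)-1,2,3,3',5'-pentamethoxy-6,7-dimethyl-4'-oxo-5,6,7,8-tetrahydrospiro[benzo[7]annulene-9,1'-cyclohexa[2,5]dien]-5-yl acetate (CNP0143674.1) | COC1=CC2(C=C(OC)C1=O)C[C@@H](C)[C@H](C)[C@@H](OC(C)=O)c1cc(OC)c(OC)c(OC)c12 | target

Total step count: 10. Longest linear sequence: 10 steps (1 to 18).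

Steps most likely to fail

Step 5. The cross-conjugated dienone may be destroyed at 130 °C by acid-induced rearrangement or by conjugate addition of the amine, or rhodium may fail to insert beside the quaternary spiro carbon. The fallback closes the ring by olefin metathesis; it sets out from 4 and returns at 12. Phenol 4 is O-alkylated with 3-chloro-2-methylpropene (K2CO3, DMF) to the methallyl ether F1. Two successive enolate methylations (LiN(SiMe3)2, MeI, THF, −78 °C) lead through the propanoyl ketone F2, which is not isolated, to the isobutyryl ketone F3. Heating (N,N-diethylaniline, 180 °C) should bring about a para-Claisen rearrangement through the ortho-dienone F4, not isolated, to the 4-aryl-4-(2-methylallyl)cyclohexadienone F5. Dehydrogenation with IBX (DMSO, 70 °C) gives the 2-methylacryloyl ketone F6. Ring-closing metathesis (second-generation Hoveyda–Grubbs catalyst, toluene, 80 °C) then joins the two 1,1-disubstituted alkenes into the tetrasubstituted C6=C7 bond of 12.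

Step 6. Hydride transfer to the hindered aryl alkenyl ketone may be slow, or the catalyst may discriminate poorly between its two faces. The fallback moves enantiocontrol to the later ketone reduction; it sets out from 12 and returns at 17. Enone 12 is reduced 1,2 with NaBH4/CeCl3·7H2O (MeOH, −78 °C, one hydride equivalent) to the racemic allylic alcohol, that is 13 together with its enantiomer F7. Steps 7 and 8 are run on the racemate and give 14 with its enantiomer F8 and, through the enantiomeric cis-ketone F9 (not isolated), 16 with its enantiomer F10. Step 9 then acts as a kinetic resolution, since the (S,S)-catalyst should reduce only the matched (6S,7R)-ketone 16 quickly, and 17 is separated from unreacted F10.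

Step 10. The electron-rich benzylic oxyphosphonium ion may undergo β-elimination to the styrene, or ionise, in place of clean inversion. The fallback avoids the inversion; it sets out from 16 and returns at 18. Ketone 16 is reduced under catalyst control with the enantiomeric complex RuCl(p-cymene)[(R,R)-TsDPEN] (HCO2H/Et3N) to the 5R alcohol F11, trans to the C6 methyl group, which is acetylated with retention (Ac2O, pyridine, DMAP) to 18.

Further compounds
F1 | step 5 | 1-[3',4,5,5',6-pentamethoxy-4'-(2-methylallyloxy)biphenyl-2-yl]ethan-1-one | CC(=O)c1cc(OC)c(OC)c(OC)c1-c1cc(OC)c(OCC(C)=C)c(OC)c1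
F2 | step 5 | 1-[3',4,5,5',6-pentamethoxy-4'-(2-methylallyloxy)biphenyl-2-yl]propan-1-one (not isolated) | CCC(=O)c1cc(OC)c(OC)c(OC)c1-c1cc(OC)c(OCC(C)=C)c(OC)c1
F3 | step 5 | 2-methyl-1-[3',4,5,5',6-pentamethoxy-4'-(2-methylallyloxy)biphenyl-2-yl]propan-1-one | CC(C)C(=O)c1cc(OC)c(OC)c(OC)c1-c1cc(OC)c(OCC(C)=C)c(OC)c1
F4 | step 5 | 2,6-dimethoxy-6-(2-methylallyl)-4-[2,3,4-trimethoxy-6-(2-methylpropanoyl)phenyl]cyclohexa-2,4-dien-1-one (not isolated) | COC1=CC(=CC(CC(C)=C)(OC)C1=O)c1c(OC)c(OC)c(OC)cc1C(=O)C(C)C
F5 | step 5 | 2,6-dimethoxy-4-(2-methylallyl)-4-[2,3,4-trimethoxy-6-(2-methylpropanoyl)phenyl]cyclohexa-2,5-dien-1-one | COC1=CC(CC(C)=C)(C=C(OC)C1=O)c1c(OC)c(OC)c(OC)cc1C(=O)C(C)C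
F6 | step 5 | 2,6-dimethoxy-4-(2-methylallyl)-4-[2,3,4-trimethoxy-6-(2-methylprop-2-enoyl)phenyl]cyclohexa-2,5-dien-1-one | COC1=CC(CC(C)=C)(C=C(OC)C1=O)c1c(OC)c(OC)c(OC)cc1C(=O)C(C)=C
F7 | step 6 | (5R)-enantiomer of 13 | COC1=CC2(C=C(OC)C1=O)CC(C)=C(C)[C@@H](O)c1cc(OC)c(OC)c(OC)c12
F8 | step 6 | (5R,6S,7S)-enantiomer of 14 | COC1=CC2(C=C(OC)C1=O)C[C@H](C)[C@H](C)[C@@H](O)c1cc(OC)c(OC)c(OC)c12
F9 | step 6 | (6S,7S)-enantiomer of 15 (not isolated) | COC1=CC2(C=C(OC)C1=O)C[C@H](C)[C@H](C)C(=O)c1cc(OC)c(OC)c(OC)c12
F10 | step 6 | (6R,7S)-enantiomer of 16 | COC1=CC2(C=C(OC)C1=O)C[C@H](C)[C@@H](C)C(=O)c1cc(OC)c(OC)c(OC)c12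
F11 | step 10 | (5R,6S,7R)-5-hydroxy-1,2,3,3',5'-pentamethoxy-6,7-dimethyl-5,6,7,8-tetrahydrospiro[benzo[7]annulene-9,1'-cyclohexa[2,5]dien]-4'-one | COC1=CC2(C=C(OC)C1=O)C[C@@H](C)[C@H](C)[C@@H](O)c1cc(OC)c(OC)c(OC)c12
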